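**Retrosynthetic overview**
- The ten-membered ring is closed last, by an intramolecular B-alkyl Suzuki coupling (C9–C10, germacrane numbering) of an acyclic precursor that already carries the oxirane and both esters.
- That precursor comes from acetylation and hydroxyl-directed threo epoxidation (C4–C5) of the product of the key late union: a catalytic asymmetric (E)-γ-isopropylallylboration that joins a western iodo enal ester (18 non-hydrogen atoms) with an eastern allylboronate (15 non-hydrogen atoms) and sets C6 and C7.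
- The western enal comes from CBS reduction (C3) and angeloylation of an enone made from a C4 vinylmagnesium unit (from ethyl but-2-ynoate) and a C5 Weinreb amide carrying the (E)-iodoalkene (from pent-3-yn-1-ol).
- The eastern allylboronate comes from 2-methylpropanal and vinylmagnesium bromide, then acetylation and Pd2(dba)3-catalysed borylation; angelic anhydride comes from two molecules of angelic acid.
- Ring order: oxirane first (acyclic, step 18), then the cyclodecene (step 20).

Assumption: the SMILES is taken literally, i.e. (3R,4R,5R,6S,7R), 1(10)E alkene, trans-4,5-epoxide, C3 ester = angelate [(2Z)-2-methylbut-2-enoate]; germacrane numbering is used for atom labels.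

**Route**

Step 1
Reactants: 1 pent-3-yn-1-ol
Product: 2 tert-butyldimethyl(pent-3-yn-1-yloxy)silane
Conditions: TBSCl, imidazole, DMF, rt
Reagents that add atoms: tert-butyldimethylsilyl chloride, CC(C)(C)[Si](C)(C)Cl
Why: Standard silylation removes the free hydroxyl so that the regiochemistry of the following hydrozirconation is governed by sterics alone.

Step 2
Reactants: 2 tert-butyldimethyl(pent-3-yn-1-yloxy)silane
Product: 4 tert-butyl{[(3E)-4-iodopent-3-en-1-yl]oxy}dimethylsilane, via vinylzirconocene 3 (not isolated)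
Conditions: Cp2Zr(H)Cl (1.8 equiv), THF, rt → 45 °C; then I2, 0 °C
Reagents that add atoms: iodine, II
Why: syn-Hydrozirconation equilibrates zirconium to the less hindered methyl-bearing alkyne carbon and iodinolysis with retention gives the (E)-2-iodoalkene that later becomes the C1=C10 geometry.

Step 3
Reactants: 4 tert-butyl{[(3E)-4-iodopent-3-en-1-yl]oxy}dimethylsilane
Product: 7 (3E)-4-iodopent-3-enoic acid, via alcohol 5 (not isolated), via aldehyde 6 (not isolated)
Conditions: CrO3, H2SO4, H2O, acetone, 0 °C → rt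
Reagents that add atoms: water, O
Why: Jones oxidation cleaves the primary silyl ether in the acidic medium and oxidises the alcohol through the aldehyde hydrate to the acid, leaving the vinyl iodide intact.

Step 4
Reactants: 7 (3E)-4-iodopent-3-enoic acid
Product: 9 (3E)-4-iodo-N-methoxy-N-methylpent-3-enamide, via acyl imidazole 8 (not isolated)
Conditions: CDI, CH2Cl2, rt; then MeNH(OMe)·HCl, rt
Reagents that add atoms: N,O-dimethylhydroxylamine hydrochloride, CNOC.Cl
Why: Weinreb amide formation by CDI activation and aminolysis is near neutral, so the β,γ-alkene does not move into conjugation.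

Step 5
Reactants: 10 ethyl but-2-ynoate
Product: 12 ethyl (2E)-3-(tributylstannyl)but-2-enoate, via vinylcopper 11 (not isolated)
Conditions: Bu3SnH, LiN(iPr)2, THF, 0 °C; CuBr·SMe2, −78 °C; then 10, MeOH, −78 °C
Reagents that add atoms: tributyltin hydride, CCCC[SnH](CCCC)CCCC
Why: Piers stannylcupration adds Sn–Cu syn across the ynoate and kinetic protonation at −78 °C gives the (E)-β-stannyl enoate, placing the methyl cis to the ester carbon as needed for the (E)-C4=C5 unit.

Step 6
Reactants: 12 ethyl (2E)-3-(tributylstannyl)but-2-enoate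
Product: 14 (2E)-3-(tributylstannyl)but-2-en-1-ol, via aluminium alkoxide 13 (not isolated)
Conditions: iBu2AlH (2.2 equiv), CH2Cl2, −78 → 0 °C; aq. KNaC4H4O6 (potassium sodium tartrate)
Reagents that add atoms: none
Why: 1,2-Reduction of the enoate by iBu2AlH gives the allylic alcohol without touching the vinylstannane or its geometry.

Step 7
Reactants: 14 (2E)-3-(tributylstannyl)but-2-en-1-ol
Product: 16 tributyl{(2E)-4-[(4-methoxyphenyl)methoxy]but-2-en-2-yl}stannane, via sodium alkoxide 15 (not isolated)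
Conditions: NaH, THF/DMF, 0 °C; PMBCl, Bu4NI (cat.), rt
Reagents that add atoms: 4-methoxybenzyl chloride, COc1ccc(CCl)cc1
Why: Williamson etherification installs a PMB ether that survives the organometallic, borane and amide-base steps and is later removed oxidatively.

Step 8
Reactants: 16 tributyl{(2E)-4-[(4-methoxyphenyl)methoxy]but-2-en-2-yl}stannane; 9 (3E)-4-iodo-N-methoxy-N-methylpent-3-enamide
Product: 20 (2E,6E)-7-iodo-1-[(4-methoxyphenyl)methoxy]-3-methylocta-2,6-dien-4-one, via vinyllithium 17 (not isolated), via vinylmagnesium bromide 18 (not isolated), via tetrahedral magnesium adduct 19 (not isolated)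
Conditions: 16 (1.3 equiv), n-BuLi, THF, −78 °C; MgBr2·OEt2, −78 → −40 °C; then 9, −40 → 0 °C; aq. NH4Cl
Reagents that add atoms: none
Why: Tin–lithium exchange with retention, transmetalation to magnesium (which suppresses iodine–metal exchange with the vinyl iodide) and Weinreb ketone synthesis through the stable chelate give the enone without over-addition.

Step 9
Reactants: 20 (2E,6E)-7-iodo-1-[(4-methoxyphenyl)methoxy]-3-methylocta-2,6-dien-4-one
Product: 22 (2E,4R,6E)-7-iodo-1-[(4-methoxyphenyl)methoxy]-3-methylocta-2,6-dien-4-ol, via catechol borate 21 (not isolated)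
Conditions: (S)-2-methyl-CBS-oxazaborolidine (20 mol%), catecholborane, toluene, −78 °C; MeOH, aq. NaOH wash
Reagents that add atoms: none
Why: In this Corey–Bakshi–Shibata reduction the α-methyl alkenyl group is the large substituent, so the (S)-catalyst gives the (R)-carbinol (C3) just as it gives (R)-1-phenylethanol from acetophenone.

Step 10
Reactants: 23 angelic acid [(2Z)-2-methylbut-2-enoic acid]
Product: 24 angelic anhydride [(2Z)-2-methylbut-2-enoic anhydride]
Conditions: 23 (2.0 equiv in all), DCC (1.0 equiv), CH2Cl2, 0 °C → rt; filtration of the urea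
Reagents that add atoms: angelic acid (the second molecule of 23), C/C=C(/C)C(=O)O
Why: Carbodiimide dehydration condenses two molecules of the acid to the symmetric anhydride, with the water taken up by DCC, and uses no nucleophilic catalyst that could isomerise angelate to tiglate.

Step 11
Reactants: 22 (2E,4R,6E)-7-iodo-1-[(4-methoxyphenyl)methoxy]-3-methylocta-2,6-dien-4-ol; 24 angelic anhydride
Product: 26 (2E,4R,6E)-7-iodo-1-[(4-methoxyphenyl)methoxy]-3-methylocta-2,6-dien-4-yl (2Z)-2-methylbut-2-enoate, via lithium alkoxide 25 (not isolated)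
Conditions: LiN(SiMe3)2, THF, −78 °C; then 24, −78 → 0 °C
Reagents that add atoms: none
Why: Acylation of the preformed lithium alkoxide by the anhydride is a cold, DMAP-free esterification that keeps the (Z)-geometry, and it puts the angelate on a robust acyclic alcohol instead of the final strained epoxide.

Step 12
Reactants: 26 (2E,4R,6E)-7-iodo-1-[(4-methoxyphenyl)methoxy]-3-methylocta-2,6-dien-4-yl (2Z)-2-methylbut-2-enoate
Product: 27 (2E,4R,6E)-1-hydroxy-7-iodo-3-methylocta-2,6-dien-4-yl (2Z)-2-methylbut-2-enoate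
Conditions: DDQ, CH2Cl2/pH 7 buffer, 0 °C
Reagents that add atoms: none
Why: Oxidative PMB cleavage by DDQ frees the primary allylic alcohol while the ester and vinyl iodide are inert.

Step 13
Reactants: 27 (2E,4R,6E)-1-hydroxy-7-iodo-3-methylocta-2,6-dien-4-yl (2Z)-2-methylbut-2-enoate
Product: 28 (2E,4R,6E)-7-iodo-3-methyl-1-oxoocta-2,6-dien-4-yl (2Z)-2-methylbut-2-enoate
Conditions: Dess–Martin periodinane, NaHCO3, CH2Cl2, 0 °C → rt
Reagents that add atoms: none
Why: Buffered Dess–Martin oxidation gives the (E)-enal (C6 aldehyde) without base that could epimerise the γ-acyloxy centre.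

Step 14
Reactants: 29 2-methylpropanal
Product: 31 rac-4-methylpent-1-en-3-ol, via bromomagnesium alkoxide 30 (not isolated)
Conditions: CH2=CHMgBr, THF, 0 °C; aq. NH4Cl
Reagents that add atoms: vinylmagnesium bromide, C=C[Mg]Br
Why: Grignard 1,2-addition builds the C6 allyl skeleton, and its racemic carbinol centre is erased in the later π-allyl step.

Step 15
Reactants: 31 rac-4-methylpent-1-en-3-ol
Product: 32 rac-4-methylpent-1-en-3-yl acetate
Conditions: Ac2O, pyridine, DMAP (cat.), CH2Cl2, rt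
Reagents that add atoms: acetic anhydride, CC(=O)OC(C)=O
Why: Acetylation provides the allylic leaving group for palladium.

Step 16
Reactants: 32 rac-4-methylpent-1-en-3-yl acetate
Product: 33 4,4,5,5-tetramethyl-2-[(2E)-4-methylpent-2-en-1-yl]-1,3,2-dioxaborolane
Conditions: B2pin2, Pd2(dba)3 (2.5 mol%), DMSO, 50 °C
Reagents that add atoms: bis(pinacolato)diboron, CC1(C)OB(OC1(C)C)B1OC(C)(C)C(C)(C)O1
Why: Miyaura-type allylic borylation through a π-allylpalladium intermediate delivers boron to the unhindered terminus and gives the (E)-allylboronate.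

Step 17
Reactants: 28 (2E,4R,6E)-7-iodo-3-methyl-1-oxoocta-2,6-dien-4-yl (2Z)-2-methylbut-2-enoate; 33 4,4,5,5-tetramethyl-2-[(2E)-4-methylpent-2-en-1-yl]-1,3,2-dioxaborolane
Product: 35 (3S,4S,5E,7R,9E)-4-hydroxy-10-iodo-6-methyl-3-(propan-2-yl)undeca-1,5,9-trien-7-yl (2Z)-2-methylbut-2-enoate, via pinacol borate 34 (not isolated)
Conditions: 33 (1.5 equiv), (S)-TRIP [(S)-3,3′-bis(2,4,6-triisopropylphenyl)-1,1′-binaphthyl-2,2′-diyl hydrogen phosphate, the antipode that gives (S)-1-phenylbut-3-en-1-ol from benzaldehyde] (10 mol%), 4 Å MS, toluene, −30 °C; aq. NaHCO3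
Reagents that add atoms: none
Why: In this chiral phosphoric acid-catalysed allylboration the closed chair transition state turns the (E)-boronate into the anti C6/C7 pair and the (S)-acid directs attack to the Si face of the aldehyde, giving 6S and the C7 configuration of the target while leaving the vinyl group for ring closure.

Step 18
Reactants: 35 (3S,4S,5E,7R,9E)-4-hydroxy-10-iodo-6-methyl-3-(propan-2-yl)undeca-1,5,9-trien-7-yl (2Z)-2-methylbut-2-enoate
Product: 36 (1R,3E)-1-{(2R,3R)-3-[(1S,2S)-1-hydroxy-2-(propan-2-yl)but-3-en-1-yl]-2-methyloxiran-2-yl}-4-iodopent-3-en-1-yl (2Z)-2-methylbut-2-enoate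
Conditions: mCPBA, NaHCO3, CH2Cl2, 0 °C
Reagents that add atoms: 3-chloroperoxybenzoic acid, OOC(=O)c1cccc(Cl)c1
Why: In this hydroxyl-directed (Henbest) epoxidation A(1,3) strain from the C4 methyl holds H-6 in the alkene plane, so the peracid bound to the C6 hydroxyl gives the threo (4R,5R) oxirane, while the terminal vinyl, iodoalkene and enoate are far less nucleophilic.

Step 19
Reactants: 36 (1R,3E)-1-{(2R,3R)-3-[(1S,2S)-1-hydroxy-2-(propan-2-yl)but-3-en-1-yl]-2-methyloxiran-2-yl}-4-iodopent-3-en-1-yl (2Z)-2-methylbut-2-enoate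
Product: 37 (1R,3E)-1-{(2R,3R)-3-[(1S,2S)-1-(acetyloxy)-2-(propan-2-yl)but-3-en-1-yl]-2-methyloxiran-2-yl}-4-iodopent-3-en-1-yl (2Z)-2-methylbut-2-enoate
Conditions: Ac2O, pyridine, DMAP (cat.), CH2Cl2, 0 °C → rt
Reagents that add atoms: acetic anhydride, CC(=O)OC(C)=O
Why: DMAP-catalysed acetylation installs the C6 acetate and leaves no free hydroxyl next to the oxirane, and neither ester is allylic any more, so palladium cannot ionise them.

Step 20
Reactants: 37 (1R,3E)-1-{(2R,3R)-3-[(1S,2S)-1-(acetyloxy)-2-(propan-2-yl)but-3-en-1-yl]-2-methyloxiran-2-yl}-4-iodopent-3-en-1-yl (2Z)-2-methylbut-2-enoate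
Product: 39 (1(10)E,3R,4R,5R,6S,7R)-6-acetoxy-4,5-epoxygermacr-1(10)-en-3-yl (2Z)-2-methylbut-2-enoate (target), via alkyl-9-BBN borane 38 (not isolated)
Conditions: 9-BBN-H, THF, rt; then syringe-pump addition to Pd(dppf)Cl2 (20 mol%), AsPh3, Cs2CO3, DMF/THF/H2O, 2 mM, rt → 40 °C
Reagents that add atoms: none
Why: Anti-Markovnikov hydroboration of the only monosubstituted alkene followed by intramolecular B-alkyl Suzuki–Miyaura coupling with retention of the (E)-iodoalkene geometry closes the ten-membered ring (C9–C10) under high dilution without creating a stereocentre.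

**Compound list**

1 | pent-3-yn-1-ol | CC#CCCO | starting material
2 | tert-butyldimethyl(pent-3-yn-1-yloxy)silane | CC#CCCO[Si](C)(C)C(C)(C)C | intermediate
3 | chlorobis(cyclopentadienyl)[(2E)-5-(tert-butyldimethylsilyloxy)pent-2-en-2-yl]zirconium | C/C(=C\CCO[Si](C)(C)C(C)(C)C)[Zr](Cl)(C1C=CC=C1)C1C=CC=C1 | intermediate
4 | tert-butyl{[(3E)-4-iodopent-3-en-1-yl]oxy}dimethylsilane | C/C(I)=C\CCO[Si](C)(C)C(C)(C)C | intermediate
5 | (3E)-4-iodopent-3-en-1-ol | C/C(I)=C\CCO | intermediate
6 | (3E)-4-iodopent-3-enal | C/C(I)=C\CC=O | intermediate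
7 | (3E)-4-iodopent-3-enoic acid | C/C(I)=C\CC(=O)O | intermediate
8 | (3E)-1-(1H-imidazol-1-yl)-4-iodopent-3-en-1-one | C/C(I)=C\CC(=O)n1ccnc1 | intermediate
9 | (3E)-4-iodo-N-methoxy-N-methylpent-3-enamide | C/C(I)=C\CC(=O)N(C)OC | intermediate
10 | ethyl but-2-ynoate | CC#CC(=O)OCC | starting material
11 | ethyl (2Z)-2-cuprio-3-(tributylstannyl)but-2-enoate | C/C(=C(/[Cu])C(=O)OCC)[Sn](CCCC)(CCCC)CCCC | intermediate
12 | ethyl (2E)-3-(tributylstannyl)but-2-enoate | C/C(=C\C(=O)OCC)[Sn](CCCC)(CCCC)CCCC | intermediate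
13 | diisobutyl{[(2E)-3-(tributylstannyl)but-2-en-1-yl]oxy}alane | C/C(=C\CO[Al](CC(C)C)CC(C)C)[Sn](CCCC)(CCCC)CCCC | intermediate
14 | (2E)-3-(tributylstannyl)but-2-en-1-ol | C/C(=C\CO)[Sn](CCCC)(CCCC)CCCC | intermediate
15 | sodium (2E)-3-(tributylstannyl)but-2-en-1-olate | C/C(=C\C[O-])[Sn](CCCC)(CCCC)CCCC.[Na+] | intermediate
16 | tributyl{(2E)-4-[(4-methoxyphenyl)methoxy]but-2-en-2-yl}stannane | C/C(=C\COCc1ccc(OC)cc1)[Sn](CCCC)(CCCC)CCCC | intermediate
17 | lithio analogue of 16 (Li in place of SnBu3, geometry retained) | C/C([Li])=C\COCc1ccc(OC)cc1 | intermediate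
18 | bromo{(2E)-4-[(4-methoxyphenyl)methoxy]but-2-en-2-yl}magnesium | C/C([Mg]Br)=C\COCc1ccc(OC)cc1 | intermediate
19 | bromomagnesium salt of the N-methoxy-N-methyl hemiaminal of 20 | C/C(I)=C\CC(O[Mg]Br)(N(C)OC)/C(C)=C/COCc1ccc(OC)cc1 | intermediate
20 | (2E,6E)-7-iodo-1-[(4-methoxyphenyl)methoxy]-3-methylocta-2,6-dien-4-one | C/C(I)=C\CC(=O)/C(C)=C/COCc1ccc(OC)cc1 | intermediate
21 | 2-{[(2E,4R,6E)-7-iodo-1-[(4-methoxyphenyl)methoxy]-3-methylocta-2,6-dien-4-yl]oxy}-1,3,2-benzodioxaborole | c1ccc2OB(O[C@@H](/C(C)=C/COCc3ccc(OC)cc3)C/C=C(\C)I)Oc2c1 | intermediate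
22 | (2E,4R,6E)-7-iodo-1-[(4-methoxyphenyl)methoxy]-3-methylocta-2,6-dien-4-ol | O[C@@H](/C(C)=C/COCc1ccc(OC)cc1)C/C=C(\C)I | intermediate
23 | angelic acid, (2Z)-2-methylbut-2-enoic acid | C/C=C(/C)C(=O)O | starting material
24 | angelic anhydride, (2Z)-2-methylbut-2-enoic anhydride | C/C=C(/C)C(=O)OC(=O)C(/C)=C\C | intermediate
25 | lithium alkoxide of 22 | [Li]O[C@@H](/C(C)=C/COCc1ccc(OC)cc1)C/C=C(\C)I | intermediate
26 | (2E,4R,6E)-7-iodo-1-[(4-methoxyphenyl)methoxy]-3-methylocta-2,6-dien-4-yl (2Z)-2-methylbut-2-enoate | C/C=C(/C)C(=O)O[C@@H](/C(C)=C/COCc1ccc(OC)cc1)C/C=C(\C)I | intermediate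
27 | (2E,4R,6E)-1-hydroxy-7-iodo-3-methylocta-2,6-dien-4-yl (2Z)-2-methylbut-2-enoate | C/C=C(/C)C(=O)O[C@@H](/C(C)=C/CO)C/C=C(\C)I | intermediate
28 | (2E,4R,6E)-7-iodo-3-methyl-1-oxoocta-2,6-dien-4-yl (2Z)-2-methylbut-2-enoate | C/C=C(/C)C(=O)O[C@@H](/C(C)=C/C=O)C/C=C(\C)I | intermediate
29 | 2-methylpropanal | CC(C)C=O | starting material
30 | bromomagnesium 4-methylpent-1-en-3-olate | CC(C)C(O[Mg]Br)C=C | intermediate
31 | rac-4-methylpent-1-en-3-ol | CC(C)C(O)C=C | intermediate
32 | rac-4-methylpent-1-en-3-yl acetate | CC(C)C(OC(C)=O)C=C | intermediate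
33 | 4,4,5,5-tetramethyl-2-[(2E)-4-methylpent-2-en-1-yl]-1,3,2-dioxaborolane | CC(C)/C=C/CB1OC(C)(C)C(C)(C)O1 | intermediate
34 | pinacol borate (O–Bpin ester) of 35 | C/C=C(/C)C(=O)O[C@@H](/C(C)=C/[C@@H](OB1OC(C)(C)C(C)(C)O1)[C@@H](C(C)C)C=C)C/C=C(\C)I | intermediate
35 | (3S,4S,5E,7R,9E)-4-hydroxy-10-iodo-6-methyl-3-(propan-2-yl)undeca-1,5,9-trien-7-yl (2Z)-2-methylbut-2-enoate | C/C=C(/C)C(=O)O[C@@H](/C(C)=C/[C@@H](O)[C@@H](C(C)C)C=C)C/C=C(\C)I | intermediate
36 | (1R,3E)-1-{(2R,3R)-3-[(1S,2S)-1-hydroxy-2-(propan-2-yl)but-3-en-1-yl]-2-methyloxiran-2-yl}-4-iodopent-3-en-1-yl (2Z)-2-methylbut-2-enoate | C/C=C(/C)C(=O)O[C@@H]([C@@]1(C)O[C@@H]1[C@@H](O)[C@@H](C(C)C)C=C)C/C=C(\C)I | intermediate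
37 | (1R,3E)-1-{(2R,3R)-3-[(1S,2S)-1-(acetyloxy)-2-(propan-2-yl)but-3-en-1-yl]-2-methyloxiran-2-yl}-4-iodopent-3-en-1-yl (2Z)-2-methylbut-2-enoate | C/C=C(/C)C(=O)O[C@@H]([C@@]1(C)O[C@@H]1[C@@H](OC(C)=O)[C@@H](C(C)C)C=C)C/C=C(\C)I | intermediate
38 | B-alkyl-9-BBN from 37 (CH=CH2 converted to CH2CH2–B(C8H14)) | C/C=C(/C)C(=O)O[C@@H]([C@@]1(C)O[C@@H]1[C@@H](OC(C)=O)[C@@H](C(C)C)CCB1C2CCCC1CCC2)C/C=C(\C)I | intermediate
39 | (1(10)E,3R,4R,5R,6S,7R)-6-acetoxy-4,5-epoxygermacr-1(10)-en-3-yl (2Z)-2-methylbut-2-enoate | C/C=C(/C)C(=O)O[C@@H]1C/C=C(\C)CC[C@H](C(C)C)[C@H](OC(C)=O)[C@H]2O[C@@]21C | target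

**Totals**

Total step count: 20.
Longest linear sequence: 13 steps (steps 1–4, 8, 9, 11–13, 17–20).

**Steps most likely to fail, with fallbacks**

The ring closure of step 20 is the largest risk: a strained (E)-cyclodecene must form by intramolecular B-alkyl Suzuki coupling, in aqueous base and with two esters present. The fallback sets out from 37 and comes back at 39. Hydroboration of 37 to 38 with oxidative work-up (NaBO3, THF/H2O) gives the primary alcohol F1. Appel iodination (I2, PPh3, imidazole) gives the primary iodide F2. Zinc insertion (Zn dust, LiCl, THF, 25 °C), which is selective for the alkyl iodide over the vinyl iodide, gives the alkylzinc iodide F3. A base-free intramolecular Negishi coupling (Pd(PtBu3)2, THF/NMP, high dilution) then closes the ring to 39.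

The key union of step 17 may be slow or poorly selective, because a γ-isopropyl boronate must add to a β,β-disubstituted enal under catalyst control. The fallback sets out from 31 and 28 and comes back at 35. PBr3 (Et2O, −20 °C) converts 31 with allylic transposition into (2E)-1-bromo-4-methylpent-2-ene F4. A catalytic asymmetric Nozaki–Hiyama–Kishi allylation of 28 with F4 follows (CrCl2 cat., Mn, Me3SiCl, chiral carbazole bis(oxazoline) ligand of the antipode that gives Si-face addition, THF). The allylchromium species is anti-selective whatever the bromide geometry and gives the trimethylsilyl ether F5, which citric acid in MeOH cleaves to 35.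

In step 8 the vinylmagnesium reagent may enolise the β,γ-unsaturated Weinreb amide instead of adding to it. The fallback sets out from 4 and comes back at 20. Bu4NF (THF) releases 5, and Dess–Martin oxidation gives 6, which is used at once. Reagent 18 (made from 16 as in step 8) adds at −78 °C to give the racemic allylic alcohol F6. Dess–Martin oxidation of F6 gives 20, and step 9 then sets C3 as before.

**Further compounds**

F1 | step 20 | (1R,3E)-1-{(2R,3R)-3-[(1S,2R)-1-(acetyloxy)-4-hydroxy-2-(propan-2-yl)butyl]-2-methyloxiran-2-yl}-4-iodopent-3-en-1-yl (2Z)-2-methylbut-2-enoate | C/C=C(/C)C(=O)O[C@@H]([C@@]1(C)O[C@@H]1[C@@H](OC(C)=O)[C@@H](C(C)C)CCO)C/C=C(\C)I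
F2 | step 20 | (1R,3E)-1-{(2R,3R)-3-[(1S,2R)-1-(acetyloxy)-4-iodo-2-(propan-2-yl)butyl]-2-methyloxiran-2-yl}-4-iodopent-3-en-1-yl (2Z)-2-methylbut-2-enoate | C/C=C(/C)C(=O)O[C@@H]([C@@]1(C)O[C@@H]1[C@@H](OC(C)=O)[C@@H](C(C)C)CCI)C/C=C(\C)I
F3 | step 20 | alkylzinc iodide from F2 (CH2I converted to CH2ZnI) | C/C=C(/C)C(=O)O[C@@H]([C@@]1(C)O[C@@H]1[C@@H](OC(C)=O)[C@@H](C(C)C)CC[Zn]I)C/C=C(\C)I
F4 | step 17 | (2E)-1-bromo-4-methylpent-2-ene | CC(C)/C=C/CBr
F5 | step 17 | trimethylsilyl ether of 35 | C/C=C(/C)C(=O)O[C@@H](/C(C)=C/[C@@H](O[Si](C)(C)C)[C@@H](C(C)C)C=C)C/C=C(\C)I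
F6 | step 8 | rac-(2E,6E)-7-iodo-1-[(4-methoxyphenyl)methoxy]-3-methylocta-2,6-dien-4-ol | OC(/C(C)=C/COCc1ccc(OC)cc1)C/C=C(\C)I
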